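**Retrosynthetic overview**
1. Target 23 is the Steglich ester of acid 22 with epoxy ketol 15; 22 comes in three steps from glycolaldehyde dimer, a formyl ylide and tigloyl chloride.
2. 15 goes back to the open-chain (2Z,5R)-dialdehyde 13 by cutting the C1(ketone)–C6(carbinol) bond (retro-benzoin) and returning the oxirane to the enone. Forward, one flask closes first the six-membered carbocycle and then the oxirane.
3. Enabling feature: in the cyclohexanone ring, C1 is a ketone flanked by the oxygen-bearing C6 (an acyloin unit) and by the C2–C3 oxirane (a masked enone). C1 can therefore be the acyl anion of an enal, C6 an aldehyde acceptor, and the oxirane oxygen can be delivered afterwards to the enone face opposite the C5 isopropenyl group.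
4. 13 comes from Z-diol 12, and 12 from the seven-membered lactone 11, a temporary ring made by ring-closing metathesis of methacrylate 10; the ring enforces the Z alkene that holds C1 cis to C4.
5. C5 is the only centre set by a reagent (auxiliary-directed deconjugative allylation, 4 to 7); C6, C3 and C2 follow from it in the key step. Ring order: lactone (temporary), carbocycle, oxirane.

Key step: step 8

Remark: locants C1 to C6 follow the cyclohexanone ring of the target (C1 ketone, C2 methyl-bearing oxirane carbon, C3 oxirane CH, C4 CH2, C5 isopropenyl-bearing carbon, C6 acyloxy-bearing carbon).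

**Route**

Step 1
Reactants: 1 (R)-4-benzyl-1,3-oxazolidin-2-one; 2 3-methylbut-2-enoyl chloride
Product: 4 (R)-4-benzyl-3-(3-methylbut-2-enoyl)-1,3-oxazolidin-2-one, via lithium oxazolidinide 3 (not isolated)
Conditions: n-BuLi, THF, −78 °C; then 2, −78 to 0 °C
Reagents that add atoms: n-butyllithium, [Li]CCCC (its lithium is held only in intermediate 3)
Why: N-acylation of the lithiated oxazolidinone with an acid chloride is the standard entry to the imide needed for an Evans-type alkylation, and no stereocentre is formed.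

Step 2
Reactants: 4 (R)-4-benzyl-3-(3-methylbut-2-enoyl)-1,3-oxazolidin-2-one; 5 allyl iodide (3-iodoprop-1-ene)
Product: 7 (R)-4-benzyl-3-[(R)-2-(prop-1-en-2-yl)pent-4-enoyl]-1,3-oxazolidin-2-one, via sodium dienolate 6 (not isolated)
Conditions: NaN(SiMe3)2, THF, −78 °C; then 5, −78 to −45 °C; AcOH quench at low temperature
Reagents that add atoms: sodium bis(trimethylsilyl)amide, C[Si](C)(C)[N-][Si](C)(C)C.[Na+] (its sodium is held only in intermediate 6)
Why: In this Evans-type deconjugative alkylation, γ-deprotonation gives the chelated (Z)-dienolate 6, which should be allylated at its α-carbon on the face away from the benzyl group, so the auxiliary sets the isopropenyl-bearing centre (the later C5) as R while the double bond moves out of conjugation.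

Step 3
Reactants: 7 (R)-4-benzyl-3-[(R)-2-(prop-1-en-2-yl)pent-4-enoyl]-1,3-oxazolidin-2-one
Product: 8 (R)-2-(prop-1-en-2-yl)pent-4-en-1-ol
Conditions: LiBH4, MeOH (1 equiv), Et2O, 0 °C
Reagents that add atoms: none
Why: Reductive cleavage of the imide with LiBH4 gives the primary alcohol, leaves both alkenes alone and should not epimerise the allylic α-centre.

Step 4
Reactants: 8 (R)-2-(prop-1-en-2-yl)pent-4-en-1-ol; 9 methacryloyl chloride (2-methylprop-2-enoyl chloride)
Product: 10 (R)-2-(prop-1-en-2-yl)pent-4-en-1-yl 2-methylprop-2-enoate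
Conditions: Et3N, DMAP (cat.), CH2Cl2, 0 °C to rt
Reagents that add atoms: none
Why: DMAP-catalysed O-acylation of the primary alcohol attaches the methacrylate, which serves as a temporary tether and as the source of C1, C2 and the C2 methyl group.

Step 5
Reactants: 10 (R)-2-(prop-1-en-2-yl)pent-4-en-1-yl 2-methylprop-2-enoate
Product: 11 (R)-3-methyl-6-(prop-1-en-2-yl)-6,7-dihydrooxepin-2(5H)-one
Conditions: second-generation Grubbs catalyst RuCl2(=CHPh)(PCy3)(H2IMes) (5–10 mol %), toluene (2 mM), 80 °C
Reagents that add atoms: none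
Why: Ring-closing metathesis of the terminal alkene onto the methacrylate should give the seven-membered unsaturated lactone, in which the new trisubstituted double bond is necessarily Z, so C1 and C4 are fixed cis as the later six-membered ring demands; the hindered isopropenyl group should not take part.

Step 6
Reactants: 11 (R)-3-methyl-6-(prop-1-en-2-yl)-6,7-dihydrooxepin-2(5H)-one
Product: 12 (2Z,5R)-2-methyl-5-(prop-1-en-2-yl)hex-2-ene-1,6-diol
Conditions: i-Bu2AlH (4.5 equiv), CH2Cl2, −78 to 0 °C; aq. potassium sodium tartrate (KNaC4H4O6)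
Reagents that add atoms: none
Why: Exhaustive 1,2-reduction of the conjugated lactone with i-Bu2AlH opens the temporary ring to the diol with the Z geometry kept and with C1 and C6 both at the alcohol level.

Step 7
Reactants: 12 (2Z,5R)-2-methyl-5-(prop-1-en-2-yl)hex-2-ene-1,6-diol
Product: 13 (2Z,5R)-2-methyl-5-(prop-1-en-2-yl)hex-2-enedial
Conditions: (COCl)2, DMSO, CH2Cl2, −78 °C; then i-Pr2NEt, −78 to −30 °C; cold work-up, used crude at once
Reagents that add atoms: none
Why: In a Swern oxidation both alcohols are activated as alkoxysulfonium salts before base is added, so both should become aldehydes without a hydroxy aldehyde (and hence a lactol or lactone) arising, and the cold conditions with a hindered amine should keep the Z enal and the C5 centre intact.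

Step 8
Reactants: 13 (2Z,5R)-2-methyl-5-(prop-1-en-2-yl)hex-2-enedial
Product: 15 (1S,3R,4R,6S)-3-hydroxy-1-methyl-4-(prop-1-en-2-yl)-7-oxabicyclo[4.1.0]heptan-2-one, via hydroxy enone 14 (not isolated)
Conditions: 2-(pentafluorophenyl)-6,7-dihydro-5H-pyrrolo[2,1-c][1,2,4]triazol-2-ium tetrafluoroborate (15 mol %), i-Pr2NEt (15 mol %), THF (0.01 M), rt, argon; then t-BuOOH (decane solution, 2 equiv), DBU (1.2 equiv), 0 °C to rt
Reagents that add atoms: tert-butyl hydroperoxide, CC(C)(C)OO
Why: The triazolylidene adds to the conjugated aldehyde to give a Breslow intermediate whose acyl-anion carbon (C1) attacks the saturated aldehyde (C6) in a 6-exo-trig closure, an intramolecular crossed benzoin reaction whose closest precedent is the azolium-catalysed cyclisation of 1,6-dialdehydes to 2-hydroxycyclohexanones; this one event forms the C1–C6 bond, the ketone and the carbinol. The regiochemistry needed (ketone at C1) rests on the α-branched aldehyde being the poorer acyl donor and the better acceptor and on the reversibility of ketol formation, which should funnel material to the conjugated enone 14; the Z geometry locked in step 5 is what lets C1 reach C6. The new C6 centre should come out trans to the C5 isopropenyl group under thermodynamic control, since the ketol centre is epimerisable in the basic, reversible medium and the diequatorial arrangement is favoured. t-BuOOH and DBU added to the same flask then effect a Weitz–Scheffer epoxidation: conjugate addition of the peroxide anion at C3 and 3-exo-tet closure of the enolate carbon C2 onto oxygen close the oxirane, which can only be cis-fused. The peroxide should attack C3 axially on the face opposite the equatorial isopropenyl group, as in the nucleophilic epoxidation of carvone, which sets C3 and C2; the nucleophilic oxidant leaves the electron-rich isopropenyl alkene alone. High dilution and a catalytic amount of a weak amine in the first stage are there to suppress oligomerisation and epimerisation of 13 at C5.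

Step 9
Reactants: 16 1,4-dioxane-2,5-diol (glycolaldehyde dimer); 17 2-(triphenyl-λ5-phosphanylidene)propanal
Product: 19 (E)-4-hydroxy-2-methylbut-2-enal, via glycolaldehyde 18 (not isolated)
Conditions: THF, 65 °C
Reagents that add atoms: none
Why: Wittig olefination of glycolaldehyde 18 (released from its dimer on heating) with the stabilised formyl ylide should give the trisubstituted enal with E geometry, as usual for stabilised ylides.

Step 10
Reactants: 19 (E)-4-hydroxy-2-methylbut-2-enal; 20 (E)-2-methylbut-2-enoyl chloride (tigloyl chloride)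
Product: 21 (E)-3-methyl-4-oxobut-2-en-1-yl (E)-2-methylbut-2-enoate
Conditions: pyridine, DMAP (cat.), CH2Cl2, 0 °C
Reagents that add atoms: none
Why: Acylation of the primary allylic alcohol with the acid chloride under pyridine/DMAP catalysis introduces the tigloyl group without touching either double-bond geometry.

Step 11
Reactants: 21 (E)-3-methyl-4-oxobut-2-en-1-yl (E)-2-methylbut-2-enoate
Product: 22 (E)-2-methyl-4-{[(E)-2-methylbut-2-enoyl]oxy}but-2-enoic acid
Conditions: NaClO2, NaH2PO4, 2-methylbut-2-ene, t-BuOH/H2O, 0 °C to rt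
Reagents that add atoms: sodium chlorite, [Na+].[O-]Cl=O
Why: Pinnick oxidation converts the enal to the acid under buffered conditions that spare the alkenes and the ester, with 2-methylbut-2-ene trapping the hypochlorite formed.

Step 12
Reactants: 15 (1S,3R,4R,6S)-3-hydroxy-1-methyl-4-(prop-1-en-2-yl)-7-oxabicyclo[4.1.0]heptan-2-one; 22 (E)-2-methyl-4-{[(E)-2-methylbut-2-enoyl]oxy}but-2-enoic acid
Product: 23 (1S,3R,4R,6S)-1-methyl-2-oxo-4-(prop-1-en-2-yl)-7-oxabicyclo[4.1.0]heptan-3-yl (E)-2-methyl-4-{[(E)-2-methylbut-2-enoyl]oxy}but-2-enoate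
Conditions: DCC, DMAP, CH2Cl2, 0 °C to rt
Reagents that add atoms: none
Why: Steglich esterification (carbodiimide activation, acyl transfer by DMAP) acylates the secondary ketol hydroxyl at C6 with retention, since the C–O bond of the alcohol is not broken, and its near-neutral conditions should spare the epoxy ketone.

**Compound list**
1 | (R)-4-benzyl-1,3-oxazolidin-2-one | O=C1N[C@H](Cc2ccccc2)CO1 | starting material
2 | 3-methylbut-2-enoyl chloride | CC(C)=CC(=O)Cl | starting material
3 | lithium (R)-4-benzyl-2-oxo-1,3-oxazolidin-3-ide | [Li+].O=C1[N-][C@H](Cc2ccccc2)CO1 | intermediate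
4 | (R)-4-benzyl-3-(3-methylbut-2-enoyl)-1,3-oxazolidin-2-one | CC(C)=CC(=O)N1[C@H](Cc2ccccc2)COC1=O | intermediate
5 | allyl iodide (3-iodoprop-1-ene) | C=CCI | starting material
6 | sodium (Z)-1-[(R)-4-benzyl-2-oxo-1,3-oxazolidin-3-yl]-3-methylbuta-1,3-dien-1-olate | C=C(C)/C=C(\[O-])N1[C@H](Cc2ccccc2)COC1=O.[Na+] | intermediate
7 | (R)-4-benzyl-3-[(R)-2-(prop-1-en-2-yl)pent-4-enoyl]-1,3-oxazolidin-2-one | C=C(C)[C@@H](CC=C)C(=O)N1[C@H](Cc2ccccc2)COC1=O | intermediate
8 | (R)-2-(prop-1-en-2-yl)pent-4-en-1-ol | C=C(C)[C@@H](CC=C)CO | intermediate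
9 | methacryloyl chloride (2-methylprop-2-enoyl chloride) | C=C(C)C(=O)Cl | starting material
10 | (R)-2-(prop-1-en-2-yl)pent-4-en-1-yl 2-methylprop-2-enoate | C=C(C)[C@@H](CC=C)COC(=O)C(C)=C | intermediate
11 | (R)-3-methyl-6-(prop-1-en-2-yl)-6,7-dihydrooxepin-2(5H)-one | C=C(C)[C@H]1CC=C(C)C(=O)OC1 | intermediate
12 | (2Z,5R)-2-methyl-5-(prop-1-en-2-yl)hex-2-ene-1,6-diol | C=C(C)[C@@H](C/C=C(C)\CO)CO | intermediate
13 | (2Z,5R)-2-methyl-5-(prop-1-en-2-yl)hex-2-enedial | C=C(C)[C@@H](C/C=C(C)\C=O)C=O | intermediate
14 | (5R,6R)-6-hydroxy-2-methyl-5-(prop-1-en-2-yl)cyclohex-2-en-1-one | C=C(C)[C@H]1CC=C(C)C(=O)[C@@H]1O | intermediate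
15 | (1S,3R,4R,6S)-3-hydroxy-1-methyl-4-(prop-1-en-2-yl)-7-oxabicyclo[4.1.0]heptan-2-one | C=C(C)[C@H]1C[C@@H]2O[C@]2(C)C(=O)[C@@H]1O | intermediate
16 | 1,4-dioxane-2,5-diol (glycolaldehyde dimer) | OC1COC(O)CO1 | starting material
17 | 2-(triphenyl-λ5-phosphanylidene)propanal | CC(C=O)=P(c1ccccc1)(c1ccccc1)c1ccccc1 | starting material
18 | glycolaldehyde (2-hydroxyacetaldehyde) | OCC=O | intermediate
19 | (E)-4-hydroxy-2-methylbut-2-enal | O=C/C(C)=C/CO | intermediate
20 | (E)-2-methylbut-2-enoyl chloride (tigloyl chloride) | C/C=C(\C)C(=O)Cl | starting material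
21 | (E)-3-methyl-4-oxobut-2-en-1-yl (E)-2-methylbut-2-enoate | O=C/C(C)=C/COC(=O)/C(C)=C/C | intermediate
22 | (E)-2-methyl-4-{[(E)-2-methylbut-2-enoyl]oxy}but-2-enoic acid | OC(=O)/C(C)=C/COC(=O)/C(C)=C/C | intermediate
23 | (1S,3R,4R,6S)-1-methyl-2-oxo-4-(prop-1-en-2-yl)-7-oxabicyclo[4.1.0]heptan-3-yl (E)-2-methyl-4-{[(E)-2-methylbut-2-enoyl]oxy}but-2-enoate | C=C(C)[C@H]1C[C@@H]2O[C@]2(C)C(=O)[C@@H]1OC(=O)/C(C)=C/COC(=O)/C(C)=C/C | target

**Summary**
Total step count: 12. Longest linear sequence: 9 steps (steps 1 to 8, then step 12).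

The three steps most likely to fail:

1. Step 8 (key step). What may go wrong: carbene addition to the saturated aldehyde first, so that the ring closes with the reverse sense of the acyloin; base-induced epimerisation at C5 or oligomerisation of the dialdehyde before it closes; oxidative degradation of the free ketol by the peroxide in the second stage. Fallback (sets out from 13, comes back at 23): the same bond is formed reductively and without base by a SmI2-mediated pinacol cyclisation of 13 (THF, t-BuOH, −78 °C). This should give the cis-diol (1R,2S,6R)-3-methyl-6-(prop-1-en-2-yl)cyclohex-3-ene-1,2-diol F1, with the hydroxyl next to the isopropenyl group trans to it; its epimer at the allylic carbinol would converge. Chemoselective oxidation of the allylic hydroxyl with MnO2 (CH2Cl2, rt) then gives hydroxy enone 14, this time isolated. 14 is esterified with acid 22 (DCC, DMAP, CH2Cl2) to give (1R,6R)-3-methyl-2-oxo-6-(prop-1-en-2-yl)cyclohex-3-en-1-yl (E)-2-methyl-4-{[(E)-2-methylbut-2-enoyl]oxy}but-2-enoate F2. The nucleophilic epoxidation (t-BuOOH, DBU, CH2Cl2, 0 °C) is run last on F2, in which no free ketol is left and the two enoate alkenes are far less electrophilic than the enone, to give 23.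

2. Step 5. What may go wrong: slow closure of the seven-membered ring onto the electron-poor 1,1-disubstituted alkene, so that intermolecular metathesis of the terminal alkene (dimerisation) takes over. Fallback (sets out from 4, comes back at 12): the Z alkene is made by a Still–Gennari olefination in place of the ring. The sodium dienolate 6 of imide 4 is alkylated with tert-butyl bromoacetate to give tert-butyl (R)-3-[(R)-4-benzyl-2-oxo-1,3-oxazolidine-3-carbonyl]-4-methylpent-4-enoate F3. LiBH4 removes the auxiliary to give tert-butyl (R)-3-(hydroxymethyl)-4-methylpent-4-enoate F4, which is silylated at once (t-BuMe2SiCl, imidazole) to tert-butyl (R)-3-{[(tert-butyldimethylsilyl)oxy]methyl}-4-methylpent-4-enoate F5. i-Bu2AlH at −78 °C gives (R)-3-{[(tert-butyldimethylsilyl)oxy]methyl}-4-methylpent-4-enal F6. Olefination with (CF3CH2O)2P(O)CH(CH3)CO2CH3, KN(SiMe3)2 and 18-crown-6 at −78 °C should give methyl (2Z,5R)-5-{[(tert-butyldimethylsilyl)oxy]methyl}-2,6-dimethylhepta-2,6-dienoate F7. i-Bu2AlH reduces the ester to (2Z,5R)-5-{[(tert-butyldimethylsilyl)oxy]methyl}-2,6-dimethylhepta-2,6-dien-1-ol F8, and Bu4NF releases diol 12.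

3. Step 7. What may go wrong: incomplete double oxidation followed by lactol formation and over-oxidation back to the lactone, Z to E isomerisation of the enal, and loss of configuration next to the saturated aldehyde during work-up. Fallback (sets out from 11, comes back at 13): the two aldehydes are made one after the other so that no hydroxy aldehyde is ever present. Lactone 11 is opened with MeONHMe·HCl/AlMe3 to the Weinreb amide (2Z,5R)-6-hydroxy-N-methoxy-N,2-dimethyl-5-(prop-1-en-2-yl)hex-2-enamide F9. The alcohol is silylated (Et3SiCl, imidazole) to (2Z,5R)-N-methoxy-N,2-dimethyl-5-(prop-1-en-2-yl)-6-[(triethylsilyl)oxy]hex-2-enamide F10. i-Bu2AlH (−78 °C) reduces the amide through its stable chelate to (2Z,5R)-2-methyl-5-(prop-1-en-2-yl)-6-[(triethylsilyl)oxy]hex-2-enal F11. A Swern oxidation carried out directly on the primary triethylsilyl ether then gives 13, used at once in step 8.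

Further compounds
F1 | step 8 | (1R,2S,6R)-3-methyl-6-(prop-1-en-2-yl)cyclohex-3-ene-1,2-diol | C=C(C)[C@H]1CC=C(C)[C@H](O)[C@@H]1O
F2 | step 8 | (1R,6R)-3-methyl-2-oxo-6-(prop-1-en-2-yl)cyclohex-3-en-1-yl (E)-2-methyl-4-{[(E)-2-methylbut-2-enoyl]oxy}but-2-enoate | C=C(C)[C@H]1CC=C(C)C(=O)[C@@H]1OC(=O)/C(C)=C/COC(=O)/C(C)=C/C
F3 | step 5 | tert-butyl (R)-3-[(R)-4-benzyl-2-oxo-1,3-oxazolidine-3-carbonyl]-4-methylpent-4-enoate | C=C(C)[C@@H](CC(=O)OC(C)(C)C)C(=O)N1[C@H](Cc2ccccc2)COC1=O
F4 | step 5 | tert-butyl (R)-3-(hydroxymethyl)-4-methylpent-4-enoate | C=C(C)[C@@H](CC(=O)OC(C)(C)C)CO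
F5 | step 5 | tert-butyl (R)-3-{[(tert-butyldimethylsilyl)oxy]methyl}-4-methylpent-4-enoate | C=C(C)[C@@H](CC(=O)OC(C)(C)C)CO[Si](C)(C)C(C)(C)C
F6 | step 5 | (R)-3-{[(tert-butyldimethylsilyl)oxy]methyl}-4-methylpent-4-enal | C=C(C)[C@@H](CC=O)CO[Si](C)(C)C(C)(C)C
F7 | step 5 | methyl (2Z,5R)-5-{[(tert-butyldimethylsilyl)oxy]methyl}-2,6-dimethylhepta-2,6-dienoate | C=C(C)[C@@H](C/C=C(C)\C(=O)OC)CO[Si](C)(C)C(C)(C)C
F8 | step 5 | (2Z,5R)-5-{[(tert-butyldimethylsilyl)oxy]methyl}-2,6-dimethylhepta-2,6-dien-1-ol | C=C(C)[C@@H](C/C=C(C)\CO)CO[Si](C)(C)C(C)(C)C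
F9 | step 7 | (2Z,5R)-6-hydroxy-N-methoxy-N,2-dimethyl-5-(prop-1-en-2-yl)hex-2-enamide | C=C(C)[C@@H](C/C=C(C)\C(=O)N(C)OC)CO
F10 | step 7 | (2Z,5R)-N-methoxy-N,2-dimethyl-5-(prop-1-en-2-yl)-6-[(triethylsilyl)oxy]hex-2-enamide | C=C(C)[C@@H](C/C=C(C)\C(=O)N(C)OC)CO[Si](CC)(CC)CC
F11 | step 7 | (2Z,5R)-2-methyl-5-(prop-1-en-2-yl)-6-[(triethylsilyl)oxy]hex-2-enal | C=C(C)[C@@H](C/C=C(C)\C=O)CO[Si](CC)(CC)CC
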